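**Retrosynthetic overview**

1. Target 36 comes from the hexamer pentadecamethyl ether 35 (free hydroxyl at E3) by global O-demethylation.
2. The strategy rests on ring E: five contiguous oxygens, with the two crowded diaryl ethers E1–O–D4 and E6–O–F1 side by side, hydroxyls at E3, E4 and E5, and a single hydrogen at E2. Ring C repeats this pattern (C1–O–B4, C6–O–D1, hydrogen at C2).
3. Ring E is disconnected by a Danheiser benzannulation into the ABCD aryl ethynyl ether 26 (supplies E1 and E2) and the squarate-derived cyclobutenone 30 (supplies E3–E6 and the ring F ether). Ring C is made earlier by the same reaction from the AB ethynyl ether 12 and the ring D cyclobutenone 16.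
4. The ynol ethers come from hindered phenols with trichloroethylene and then n-BuLi; both cyclobutenones come from squaric acid through one common chloro methoxy squarate 3 and the mixed aryl methyl squarates. Only the uncrowded A–B ether is made by Ullmann coupling.
5. Rings A, B, D and F are bought as arenes; ring C is closed in step 12 and ring E in step 20.

Key step: step 20

Remark on the chemistry: the target has no stereocentre. Cyclobutenones 15, 16, 29 and 30 and the transient compounds 18, 20, 32 and 34 are racemic, and their stereocentres vanish when the benzene ring forms. In rings B and D, position 1 carries the ether to the preceding ring and position 4 the ether to the next ring. In rings C and E, position 1 carries the ether to the preceding ring, position 2 the hydrogen and position 6 the ether to the next ring.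

**Route**

Step 1
Reactants: 1 squaric acid
Product: 2 squaryl dichloride (3,4-dichlorocyclobut-3-ene-1,2-dione)
Conditions: (COCl)2 (2.2 equiv), DMF (cat.), CH2Cl2, rt → 40 °C
Reagents that add atoms: oxalyl chloride, ClC(=O)C(=O)Cl
Why: Vilsmeier-type chlorination, in which the chloroiminium salt from DMF and oxalyl chloride turns both vinylogous acid hydroxyls into chlorides, is the standard access to squaryl dichloride.

Step 2
Reactants: 2 squaryl dichloride
Product: 3 3-chloro-4-methoxycyclobut-3-ene-1,2-dione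
Conditions: MeOH (1.0 equiv), CH2Cl2, 0 °C → rt, Ar sweep; volatiles removed, kept as a dry CH2Cl2 stock solution
Reagents that add atoms: methanol, CO
Why: Addition–elimination of one equivalent of methanol on the vinylogous acid chloride (squarate half-ester formation) should stop at the mono-ester, because the first methoxy group donates into the ring and makes the second C–Cl carbon less electrophilic; the moisture-sensitive product is made once and divided between steps 9 and 17.

Step 3
Reactants: 4 4-bromo-2,6-dimethoxyphenol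
Product: 5 2-(benzyloxy)-5-bromo-1,3-dimethoxybenzene
Conditions: BnBr, K2CO3, DMF, 60 °C
Reagents that add atoms: benzyl bromide, BrCc1ccccc1
Why: Williamson etherification of the acidic phenol with a reactive benzylic halide masks the oxygen that later becomes B4 or D4.

Step 4
Reactants: 5 2-(benzyloxy)-5-bromo-1,3-dimethoxybenzene; 6 2,4,6-trimethoxyphenol
Product: 7 2-(benzyloxy)-1,3-dimethoxy-5-(2,4,6-trimethoxyphenoxy)benzene (AB benzyl ether)
Conditions: CuI (10 mol %), picolinic acid (20 mol %), K3PO4, DMSO, 100 °C, Ar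
Reagents that add atoms: none
Why: Ullmann diaryl ether synthesis with monovalent copper and picolinic acid couples di-ortho-substituted phenols, and the bromide carbon of 5 has two free ortho positions, so the crowding lies only on the nucleophile side.

Step 5
Reactants: 7 AB benzyl ether
Product: 8 2,6-dimethoxy-4-(2,4,6-trimethoxyphenoxy)phenol (AB phenol)
Conditions: H2 (1 atm), Pd/C, EtOAc–MeOH, rt
Reagents that add atoms: none
Why: Hydrogenolysis cleaves the benzyl ether and leaves aryl methyl ethers and the diaryl ether untouched.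

Step 6
Reactants: 8 AB phenol; 9 trichloroethylene
Product: 10 2-{[(E)-1,2-dichloroethenyl]oxy}-1,3-dimethoxy-5-(2,4,6-trimethoxyphenoxy)benzene
Conditions: K2CO3, DMF, 70 °C
Reagents that add atoms: none
Why: O-vinylation of a phenol with trichloroethylene: base generates dichloroacetylene, the phenoxide of 8 adds and anti protonation gives the (E)-1,2-dichlorovinyl ether, and the linear electrophile is indifferent to the two ortho methoxy groups.

Step 7
Reactants: 10 AB (E)-1,2-dichlorovinyl ether
Product: 12 2-(ethynyloxy)-1,3-dimethoxy-5-(2,4,6-trimethoxyphenoxy)benzene (AB ethynyl ether), via lithium acetylide 11 (not isolated)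
Conditions: n-BuLi (2.2 equiv), THF, −78 → −40 °C; then MeOH, −78 °C
Reagents that add atoms: none
Why: The dichlorovinyl ether route to alkynyl ethers: n-BuLi removes the vinyl hydrogen, loss of LiCl gives the chloroethynyl ether, chlorine–lithium exchange gives acetylide 11 and protonation gives the terminal ynol ether, while ring lithiation ortho to methoxy does not compete at −78 °C; 12 should be kept cold and used without delay.

Step 8
Reactants: 5 2-(benzyloxy)-5-bromo-1,3-dimethoxybenzene
Product: 13 4-(benzyloxy)-3,5-dimethoxyphenol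
Conditions: Pd2(dba)3 (2 mol %), tBuXPhos (8 mol %), KOH, 1,4-dioxane–H2O, 100 °C; then aq. HCl
Reagents that add atoms: potassium hydroxide, [K+].[OH-]
Why: Pd-catalysed hydroxylation of an aryl bromide (C–O cross-coupling with hydroxide) works on electron-rich bromides because the bulky biaryl phosphine favours reductive elimination of the phenol, and benzyl and methyl ethers are inert to the base.

Step 9
Reactants: 3 3-chloro-4-methoxycyclobut-3-ene-1,2-dione; 13 4-(benzyloxy)-3,5-dimethoxyphenol
Product: 14 3-[4-(benzyloxy)-3,5-dimethoxyphenoxy]-4-methoxycyclobut-3-ene-1,2-dione (ring D mixed aryl methyl squarate)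
Conditions: Et3N (1.1 equiv), CH2Cl2, −78 → 0 °C
Reagents that add atoms: none
Why: Addition–elimination on the vinylogous acid chloride (squarate ester formation): the phenoxide of 13 attacks the C–Cl carbon of 3 and not the C–OMe carbon, because chloride leaves far better than methoxide.

Step 10
Reactants: 14 ring D mixed aryl methyl squarate
Product: 15 racemic 2-[4-(benzyloxy)-3,5-dimethoxyphenoxy]-4-hydroxy-3-methoxycyclobut-2-en-1-one
Conditions: LiAlH(OtBu)3 (1.1 equiv), THF, −78 °C; aq. NH4Cl
Reagents that add atoms: none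
Why: 1,2-Reduction of one squarate carbonyl by the bulky LiAlH(OtBu)3 should occur at the carbonyl next to the methoxy carbon, which is the more electrophilic (its vinylogous donor is the weaker aryloxy group) and the less shielded; the new C4 stereocentre forms as a racemate, which is harmless because it is erased on aromatisation.

Step 11
Reactants: 15 racemic 4-hydroxycyclobutenone
Product: 16 racemic 2-[4-(benzyloxy)-3,5-dimethoxyphenoxy]-3,4-dimethoxycyclobut-2-en-1-one
Conditions: MeI (excess), Ag2O, CH2Cl2, rt, dark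
Reagents that add atoms: iodomethane, CI
Why: Purdie methylation alkylates the secondary hydroxyl under non-basic conditions that the base-labile 4-hydroxycyclobutenone tolerates, and the stereocentre stays racemic.

Step 12
Reactants: 12 AB ethynyl ether; 16 racemic ring D cyclobutenone
Product: 21 4-[4-(benzyloxy)-3,5-dimethoxyphenoxy]-5-[2,6-dimethoxy-4-(2,4,6-trimethoxyphenoxy)phenoxy]-2,3-dimethoxyphenol (ABCD tetramer; C3 hydroxyl free; D4 benzyl ether), via vinylketene 17 (not isolated), via vinylcyclobutenone 18 (not isolated), via dienylketene 19 (not isolated), via cyclohexadienone 20 (not isolated)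
Conditions: PhMe, 80 °C then 110 °C, Ar
Reagents that add atoms: none
Why: Danheiser benzannulation: ring opening of 16 to vinylketene 17, [2+2] addition to the polarised ynol ether 12 (ketene carbonyl carbon to the alkyne CH), reopening of 18 to 19, six-electron electrocyclisation to 20 and tautomerisation should close ring C with C1–O–B4 next to C6–O–D1 and the hydrogen at C2, no stereocentre surviving.

Step 13
Reactants: 21 ABCD tetramer with free C3 hydroxyl
Product: 22 2-[4-(benzyloxy)-3,5-dimethoxyphenoxy]-1-[2,6-dimethoxy-4-(2,4,6-trimethoxyphenoxy)phenoxy]-3,4,5-trimethoxybenzene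
Conditions: MeI, K2CO3, acetone, reflux
Reagents that add atoms: iodomethane, CI
Why: Williamson methylation of the only free phenol, which is flanked by one hydrogen and is unhindered.

Step 14
Reactants: 22 ABCD benzyl ether
Product: 23 4-{6-[2,6-dimethoxy-4-(2,4,6-trimethoxyphenoxy)phenoxy]-2,3,4-trimethoxyphenoxy}-2,6-dimethoxyphenol (ABCD phenol, hydroxyl at D4)
Conditions: H2 (1 atm), Pd/C, EtOAc–MeOH, rt
Reagents that add atoms: none
Why: Hydrogenolysis removes the single benzyl group, and methyl and diaryl ethers are stable.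

Step 15
Reactants: 23 ABCD phenol; 9 trichloroethylene
Product: 24 ABCD (E)-1,2-dichlorovinyl ether (dichlorovinyl on the D4 oxygen)
Conditions: K2CO3, DMF, 70 °C
Reagents that add atoms: none
Why: The same O-vinylation through dichloroacetylene as in step 6 reaches the di-ortho-methoxy phenol oxygen without any aryl coupling and gives the (E)-isomer by anti addition.

Step 16
Reactants: 24 ABCD (E)-1,2-dichlorovinyl ether
Product: 26 ABCD aryl ethynyl ether (ethynyl on the D4 oxygen), via lithium acetylide 25 (not isolated)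
Conditions: n-BuLi (2.2 equiv), THF, −78 → −40 °C; then MeOH, −78 °C
Reagents that add atoms: none
Why: Elimination and chlorine–lithium exchange as in step 7 give acetylide 25, whose protonation gives the terminal ynol ether; the low temperature and exact stoichiometry keep the many anisole rings from being lithiated, and 26 should be filtered through basic alumina and used at once.

Step 17
Reactants: 3 3-chloro-4-methoxycyclobut-3-ene-1,2-dione; 27 3,4,5-trimethoxyphenol
Product: 28 3-methoxy-4-(3,4,5-trimethoxyphenoxy)cyclobut-3-ene-1,2-dione (ring F mixed aryl methyl squarate)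
Conditions: Et3N (1.1 equiv), CH2Cl2, −78 → 0 °C
Reagents that add atoms: none
Why: Addition–elimination on the vinylogous acid chloride as in step 9; under base the phenoxide reacts at oxygen with the acyl-type electrophile and not at its electron-rich ring carbons.

Step 18
Reactants: 28 ring F mixed aryl methyl squarate
Product: 29 racemic 4-hydroxy-3-methoxy-2-(3,4,5-trimethoxyphenoxy)cyclobut-2-en-1-one
Conditions: LiAlH(OtBu)3 (1.1 equiv), THF, −78 °C; aq. NH4Cl
Reagents that add atoms: none
Why: Regioselective 1,2-reduction as in step 10, with hydride expected at the carbonyl adjacent to the methoxy carbon for electronic and steric reasons; the new stereocentre is racemic and is lost in step 20.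

Step 19
Reactants: 29 racemic 4-hydroxycyclobutenone
Product: 30 racemic 3,4-dimethoxy-2-(3,4,5-trimethoxyphenoxy)cyclobut-2-en-1-one
Conditions: MeI (excess), Ag2O, CH2Cl2, rt, dark
Reagents that add atoms: iodomethane, CI
Why: Purdie methylation under non-basic conditions, as in step 11, caps the hydroxyl that becomes the E4 oxygen.

Step 20
Reactants: 26 ABCD aryl ethynyl ether; 30 racemic 3,4-dimethoxy-2-(3,4,5-trimethoxyphenoxy)cyclobut-2-en-1-one
Product: 35 hexamer pentadecamethyl ether (free hydroxyl at E3), via vinylketene 31 (not isolated), via vinylcyclobutenone 32 (not isolated), via dienylketene 33 (not isolated), via cyclohexadienone 34 (not isolated)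
Conditions: PhMe, 80 °C (slow addition of 30, 1.5 equiv), then 110 °C, Ar
Reagents that add atoms: none
Why: On heating, 30 undergoes four-electron conrotatory ring opening (the C4 methoxy turning outward) to vinylketene 31, whose electrophilic carbonyl carbon bonds to the oxygen-free terminal carbon of ynol ether 26 (E2–E3) while the aryloxy-bearing ketene carbon bonds to the oxygen-bearing alkyne carbon (E1–E6), giving 4-vinylcyclobutenone 32. Compound 32 reopens with the aryloxy group outward and the dimethoxyvinyl group inward to dienylketene 33, and ring E is closed by six-electron electrocyclisation between the ketene carbon and the methoxy-bearing vinyl terminus (E3–E4) to cyclohexadienone 34, which tautomerises to the E3 phenol. The closest known reaction type is the Danheiser benzannulation of a cyclobutenone with an alkynyl ether, here with a squarate-derived trioxygenated cyclobutenone. No stereocentre is created, and those of 30, 32 and 34 are erased on aromatisation. The selectivity needed is regiochemical, and the polarisation of the ynol ether secures it, so that the ring D oxygen at E1 lies next to the ring F oxygen at E6 and the hydrogen at E2 next to the new hydroxyl. Slow addition of 30 keeps the vinylketene concentration low, which should hold back its dimerisation and the acylation of the product phenol.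

Step 21
Reactants: 35 hexamer pentadecamethyl ether
Product: 36 target CNP0114537.0 (ABCDEF hexamer with sixteen free hydroxyls)
Conditions: BBr3 (40 equiv), CH2Cl2, −78 °C → rt, Ar; then MeOH, H2O, 0 °C
Reagents that add atoms: none
Why: Lewis acid O-demethylation: BBr3 complexes each methoxy oxygen and bromide removes the methyl group while diaryl ether bonds are inert; the polyphenol is oxidation-prone, so quench and isolation should be done under argon with degassed solvents.

**Compound list**

1 | squaric acid | OC1=C(O)C(=O)C1=O | starting material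
2 | squaryl dichloride (3,4-dichlorocyclobut-3-ene-1,2-dione) | ClC1=C(Cl)C(=O)C1=O | intermediate
3 | 3-chloro-4-methoxycyclobut-3-ene-1,2-dione | COC1=C(Cl)C(=O)C1=O | intermediate
4 | 4-bromo-2,6-dimethoxyphenol | COc1cc(Br)cc(OC)c1O | starting material
5 | 2-(benzyloxy)-5-bromo-1,3-dimethoxybenzene | COc1cc(Br)cc(OC)c1OCc1ccccc1 | intermediate
6 | 2,4,6-trimethoxyphenol | COc1cc(OC)c(O)c(OC)c1 | starting material
7 | 2-(benzyloxy)-1,3-dimethoxy-5-(2,4,6-trimethoxyphenoxy)benzene (AB benzyl ether) | COc1cc(OC)c(Oc2cc(OC)c(OCc3ccccc3)c(OC)c2)c(OC)c1 | intermediate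
8 | 2,6-dimethoxy-4-(2,4,6-trimethoxyphenoxy)phenol (AB phenol) | COc1cc(OC)c(Oc2cc(OC)c(O)c(OC)c2)c(OC)c1 | intermediate
9 | trichloroethylene | ClC=C(Cl)Cl | starting material
10 | 2-{[(E)-1,2-dichloroethenyl]oxy}-1,3-dimethoxy-5-(2,4,6-trimethoxyphenoxy)benzene | COc1cc(OC)c(Oc2cc(OC)c(O/C(Cl)=C\Cl)c(OC)c2)c(OC)c1 | intermediate
11 | lithium [2,6-dimethoxy-4-(2,4,6-trimethoxyphenoxy)phenoxy]acetylide | [Li]C#COc1c(OC)cc(Oc2c(OC)cc(OC)cc2OC)cc1OC | intermediate (not isolated)
12 | 2-(ethynyloxy)-1,3-dimethoxy-5-(2,4,6-trimethoxyphenoxy)benzene (AB ethynyl ether) | C#COc1c(OC)cc(Oc2c(OC)cc(OC)cc2OC)cc1OC | intermediate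
13 | 4-(benzyloxy)-3,5-dimethoxyphenol | COc1cc(O)cc(OC)c1OCc1ccccc1 | intermediate
14 | 3-[4-(benzyloxy)-3,5-dimethoxyphenoxy]-4-methoxycyclobut-3-ene-1,2-dione | COC1=C(Oc2cc(OC)c(OCc3ccccc3)c(OC)c2)C(=O)C1=O | intermediate
15 | racemic 2-[4-(benzyloxy)-3,5-dimethoxyphenoxy]-4-hydroxy-3-methoxycyclobut-2-en-1-one | COC1=C(Oc2cc(OC)c(OCc3ccccc3)c(OC)c2)C(=O)C1O | intermediate
16 | racemic 2-[4-(benzyloxy)-3,5-dimethoxyphenoxy]-3,4-dimethoxycyclobut-2-en-1-one | COC1C(OC)=C(Oc2cc(OC)c(OCc3ccccc3)c(OC)c2)C1=O | intermediate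
17 | (Z)-2-[4-(benzyloxy)-3,5-dimethoxyphenoxy]-3,4-dimethoxybuta-1,3-dien-1-one (vinylketene) | CO/C=C(\OC)C(Oc1cc(OC)c(OCc2ccccc2)c(OC)c1)=C=O | intermediate (not isolated)
18 | racemic 4-[4-(benzyloxy)-3,5-dimethoxyphenoxy]-4-[(Z)-1,2-dimethoxyethenyl]-3-[2,6-dimethoxy-4-(2,4,6-trimethoxyphenoxy)phenoxy]cyclobut-2-en-1-one | CO/C=C(\OC)C1(Oc2cc(OC)c(OCc3ccccc3)c(OC)c2)C(=O)C=C1Oc1c(OC)cc(Oc2c(OC)cc(OC)cc2OC)cc1OC | intermediate (not isolated)
19 | (3Z,5Z)-4-[4-(benzyloxy)-3,5-dimethoxyphenoxy]-3-[2,6-dimethoxy-4-(2,4,6-trimethoxyphenoxy)phenoxy]-5,6-dimethoxyhexa-1,3,5-trien-1-one (dienylketene) | O=C=C/C(Oc1c(OC)cc(Oc2c(OC)cc(OC)cc2OC)cc1OC)=C(Oc1cc(OC)c(OCc2ccccc2)c(OC)c1)\C(OC)=C\OC | intermediate (not isolated)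
20 | racemic 4-[4-(benzyloxy)-3,5-dimethoxyphenoxy]-3-[2,6-dimethoxy-4-(2,4,6-trimethoxyphenoxy)phenoxy]-5,6-dimethoxycyclohexa-2,4-dien-1-one | COC1C(=O)C=C(Oc2c(OC)cc(Oc3c(OC)cc(OC)cc3OC)cc2OC)C(Oc2cc(OC)c(OCc3ccccc3)c(OC)c2)=C1OC | intermediate (not isolated)
21 | 4-[4-(benzyloxy)-3,5-dimethoxyphenoxy]-5-[2,6-dimethoxy-4-(2,4,6-trimethoxyphenoxy)phenoxy]-2,3-dimethoxyphenol (ABCD tetramer, C3 hydroxyl free, D4 benzyl ether) | COc1c(O)cc(Oc2c(OC)cc(Oc3c(OC)cc(OC)cc3OC)cc2OC)c(Oc2cc(OC)c(OCc3ccccc3)c(OC)c2)c1OC | intermediate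
22 | 2-[4-(benzyloxy)-3,5-dimethoxyphenoxy]-1-[2,6-dimethoxy-4-(2,4,6-trimethoxyphenoxy)phenoxy]-3,4,5-trimethoxybenzene | COc1c(OC)cc(Oc2c(OC)cc(Oc3c(OC)cc(OC)cc3OC)cc2OC)c(Oc2cc(OC)c(OCc3ccccc3)c(OC)c2)c1OC | intermediate
23 | 4-{6-[2,6-dimethoxy-4-(2,4,6-trimethoxyphenoxy)phenoxy]-2,3,4-trimethoxyphenoxy}-2,6-dimethoxyphenol (ABCD phenol, hydroxyl at D4) | COc1c(OC)cc(Oc2c(OC)cc(Oc3c(OC)cc(OC)cc3OC)cc2OC)c(Oc2cc(OC)c(O)c(OC)c2)c1OC | intermediate
24 | ABCD (E)-1,2-dichlorovinyl ether (dichlorovinyl on the D4 oxygen of 23) | COc1c(OC)cc(Oc2c(OC)cc(Oc3c(OC)cc(OC)cc3OC)cc2OC)c(Oc2cc(OC)c(O/C(Cl)=C\Cl)c(OC)c2)c1OC | intermediate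
25 | lithium acetylide of the ABCD ynol ether | [Li]C#COc1c(OC)cc(Oc2c(OC)c(OC)c(OC)cc2Oc2c(OC)cc(Oc3c(OC)cc(OC)cc3OC)cc2OC)cc1OC | intermediate (not isolated)
26 | ABCD aryl ethynyl ether (ethynyl on the D4 oxygen) | C#COc1c(OC)cc(Oc2c(OC)c(OC)c(OC)cc2Oc2c(OC)cc(Oc3c(OC)cc(OC)cc3OC)cc2OC)cc1OC | intermediate
27 | 3,4,5-trimethoxyphenol | COc1cc(O)cc(OC)c1OC | starting material
28 | 3-methoxy-4-(3,4,5-trimethoxyphenoxy)cyclobut-3-ene-1,2-dione | COC1=C(Oc2cc(OC)c(OC)c(OC)c2)C(=O)C1=O | intermediate
29 | racemic 4-hydroxy-3-methoxy-2-(3,4,5-trimethoxyphenoxy)cyclobut-2-en-1-one | COC1=C(Oc2cc(OC)c(OC)c(OC)c2)C(=O)C1O | intermediate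
30 | racemic 3,4-dimethoxy-2-(3,4,5-trimethoxyphenoxy)cyclobut-2-en-1-one | COC1C(OC)=C(Oc2cc(OC)c(OC)c(OC)c2)C1=O | intermediate
31 | (Z)-3,4-dimethoxy-2-(3,4,5-trimethoxyphenoxy)buta-1,3-dien-1-one (vinylketene) | CO/C=C(\OC)C(Oc1cc(OC)c(OC)c(OC)c1)=C=O | intermediate (not isolated)
32 | racemic 4-[(Z)-1,2-dimethoxyethenyl]-4-(3,4,5-trimethoxyphenoxy)-3-(ABCD aryloxy)cyclobut-2-en-1-one | CO/C=C(\OC)C1(Oc2cc(OC)c(OC)c(OC)c2)C(=O)C=C1Oc1c(OC)cc(Oc2c(OC)c(OC)c(OC)cc2Oc2c(OC)cc(Oc3c(OC)cc(OC)cc3OC)cc2OC)cc1OC | intermediate (not isolated)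
33 | (3Z,5Z)-5,6-dimethoxy-4-(3,4,5-trimethoxyphenoxy)-3-(ABCD aryloxy)hexa-1,3,5-trien-1-one (dienylketene) | O=C=C/C(Oc1c(OC)cc(Oc2c(OC)c(OC)c(OC)cc2Oc2c(OC)cc(Oc3c(OC)cc(OC)cc3OC)cc2OC)cc1OC)=C(Oc1cc(OC)c(OC)c(OC)c1)\C(OC)=C\OC | intermediate (not isolated)
34 | racemic 5,6-dimethoxy-4-(3,4,5-trimethoxyphenoxy)-3-(ABCD aryloxy)cyclohexa-2,4-dien-1-one | COC1C(=O)C=C(Oc2c(OC)cc(Oc3c(OC)c(OC)c(OC)cc3Oc3c(OC)cc(Oc4c(OC)cc(OC)cc4OC)cc3OC)cc2OC)C(Oc2cc(OC)c(OC)c(OC)c2)=C1OC | intermediate (not isolated)
35 | hexamer pentadecamethyl ether with free hydroxyl at E3 | COc1c(O)cc(Oc2c(OC)cc(Oc3c(OC)c(OC)c(OC)cc3Oc3c(OC)cc(Oc4c(OC)cc(OC)cc4OC)cc3OC)cc2OC)c(Oc2cc(OC)c(OC)c(OC)c2)c1OC | intermediate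
36 | CNP0114537.0 (ABCDEF hexamer, sixteen free hydroxyls) | Oc1cc(O)c(Oc2cc(O)c(Oc3cc(O)c(O)c(O)c3Oc3cc(O)c(Oc4cc(O)c(O)c(O)c4Oc4cc(O)c(O)c(O)c4)c(O)c3)c(O)c2)c(O)c1 | target

**Totals and risks**

Total step count: 21. Longest linear sequence: 12 steps (steps 3, 4, 5, 6, 7, 12, 13, 14, 15, 16, 20, 21); the squarate branch through steps 1, 2, 9, 10 and 11 into step 12 is equally long.

The three steps most likely to fail:

1. Step 20 (ring E benzannulation). Thermal oligomerisation of the large aryl ethynyl ether and dimerisation of the vinylketene may outrun the bimolecular ketene–alkyne cycloaddition, and the new E3 phenol may be acylated by vinylketene. The fallback sets out from phenol 23 and comes back to the route at target 36; it gives up the benzannulation for ring E and makes the E1–O–D4 ether by copper coupling of a ready-made E–F fragment. Commercial 2,3,4-trimethoxyphenol would be iodinated ortho to its hydroxyl (NIS, MeCN, 0 °C) to 6-iodo-2,3,4-trimethoxyphenol F1. Chan–Lam O-arylation of F1 with 3,4,5-trimethoxyphenylboronic acid (Cu(OAc)2, pyridine, 4 Å sieves, CH2Cl2, air) would give 1-iodo-3,4,5-trimethoxy-2-(3,4,5-trimethoxyphenoxy)benzene F2. Ullmann coupling of 23 with F2 (CuI, picolinic acid, K3PO4, DMSO, 110 °C) would give the hexamer hexadecamethyl ether F3, which BBr3 in CH2Cl2 would demethylate to 36.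

2. Step 12 (ring C benzannulation). The same competition between ynol ether self-condensation, ketene dimerisation and the productive cycloaddition applies, and this is the first trial of the reactivity. The fallback sets out from bromide 5 and phenol 8 and comes back at 22. Bromide 5 would be converted (n-BuLi, THF, −78 °C; B(OiPr)3; aq. HCl) into [4-(benzyloxy)-3,5-dimethoxyphenyl]boronic acid F4. Chan–Lam coupling of F4 with 6-iodo-2,3,4-trimethoxyphenol F1 (Cu(OAc)2, pyridine, 4 Å sieves, CH2Cl2, air) would give 2-[4-(benzyloxy)-3,5-dimethoxyphenoxy]-1-iodo-3,4,5-trimethoxybenzene F5. Ullmann coupling of 8 with F5 (CuI, picolinic acid, K3PO4, DMSO, 110 °C) would give 22 directly, without the methylation of step 13.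

3. Step 18 (regioselective reduction of the mixed squarate; step 10 is the same operation in the ring D series). Hydride may be delivered to the other carbonyl, or may displace the aryloxy group by conjugate addition–elimination, which would put the ring F ether on the wrong ring E carbon. The fallback sets out from 2 and 27 and comes back at 30; it removes the regiochemical question by using a symmetrical squarate. Dichloride 2 with two equivalents of 27 (Et3N, CH2Cl2, −78 → 0 °C) would give 3,4-bis(3,4,5-trimethoxyphenoxy)cyclobut-3-ene-1,2-dione F6. Reduction (LiAlH(OtBu)3, THF, −78 °C) can then give only racemic 4-hydroxy-2,3-bis(3,4,5-trimethoxyphenoxy)cyclobut-2-en-1-one F7. Purdie methylation (MeI, Ag2O) would give racemic 4-methoxy-2,3-bis(3,4,5-trimethoxyphenoxy)cyclobut-2-en-1-one F8. Methanolysis (MeOH, Et3N cat., 0 °C → rt) would exchange only the aryloxy group on C3, the β-carbon of the enone and a vinylogous aryl ester, giving 30 and returning one equivalent of 27.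

**Further compounds**

F1 | step 20 | 6-iodo-2,3,4-trimethoxyphenol | COc1cc(I)c(O)c(OC)c1OC
F2 | step 20 | 1-iodo-3,4,5-trimethoxy-2-(3,4,5-trimethoxyphenoxy)benzene | COc1cc(I)c(Oc2cc(OC)c(OC)c(OC)c2)c(OC)c1OC
F3 | step 20 | hexamer hexadecamethyl ether | COc1c(OC)cc(Oc2c(OC)cc(Oc3c(OC)c(OC)c(OC)cc3Oc3c(OC)cc(Oc4c(OC)cc(OC)cc4OC)cc3OC)cc2OC)c(Oc2cc(OC)c(OC)c(OC)c2)c1OC
F4 | step 12 | [4-(benzyloxy)-3,5-dimethoxyphenyl]boronic acid | COc1cc(B(O)O)cc(OC)c1OCc1ccccc1
F5 | step 12 | 2-[4-(benzyloxy)-3,5-dimethoxyphenoxy]-1-iodo-3,4,5-trimethoxybenzene | COc1cc(I)c(Oc2cc(OC)c(OCc3ccccc3)c(OC)c2)c(OC)c1OC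
F6 | step 18 | 3,4-bis(3,4,5-trimethoxyphenoxy)cyclobut-3-ene-1,2-dione | COc1cc(OC2=C(Oc3cc(OC)c(OC)c(OC)c3)C(=O)C2=O)cc(OC)c1OC
F7 | step 18 | racemic 4-hydroxy-2,3-bis(3,4,5-trimethoxyphenoxy)cyclobut-2-en-1-one | COc1cc(OC2=C(Oc3cc(OC)c(OC)c(OC)c3)C(=O)C2O)cc(OC)c1OC
F8 | step 18 | racemic 4-methoxy-2,3-bis(3,4,5-trimethoxyphenoxy)cyclobut-2-en-1-one | COC1C(Oc2cc(OC)c(OC)c(OC)c2)=C(Oc2cc(OC)c(OC)c(OC)c2)C1=O
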